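Pentasubstituted ring A (only C6 bears hydrogen) is cut into a four-carbon vinylketene unit and a two-carbon ynol ether. One thermal benzannulation of 3-(benzyloxy)cyclobut-2-en-1-one with a 1-methoxyalkyne that already carries the silylated C8 side chain forms C8–C8a and C6–C7 and closes ring A at C4a–C8a. It delivers the three meta oxygens in three different states: free at C8a, benzylated at C5, methylated at C7, with the chain locked between C7 and C8a. The feature exploited is this 1,3,5-trioxygenated ring with its contiguous O–alkyl–O array. The free phenol then carries ring C: Mitsunobu inversion sets C2, and acylation at C4a closes the pyranone.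

Key step: step 5

Remark on sourcing: 3-ethoxycyclobut-2-en-1-one and (R)-1-phenylbut-3-en-1-ol are taken as purchasable; the former is otherwise the [2+2] adduct of ketene and ethoxyacetylene, the latter the product of an asymmetric allylation of benzaldehyde.

Step 1
Reactants: 1 3-methylbutane-1,3-diol
Product: 2 4-iodo-2-methylbutan-2-ol
Conditions: I2, PPh3, imidazole, CH2Cl2, 0 °C to rt
Reagents that add atoms: iodine, II
Why: Appel-type iodination, in which only the primary hydroxyl is activated and displaced by iodide (SN2) while the tertiary hydroxyl is too hindered to react, and the base-free work-up avoids closure to the oxetane.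

Step 2
Reactants: 2 4-iodo-2-methylbutan-2-ol
Product: 3 triethyl[(4-iodo-2-methylbutan-2-yl)oxy]silane
Conditions: TESOTf, 2,6-lutidine, CH2Cl2, −78 to 0 °C
Reagents that add atoms: triethylsilyl trifluoromethanesulfonate, CC[Si](CC)(CC)OS(=O)(=O)C(F)(F)F
Why: Silylation with a silyl triflate and a hindered pyridine base is the standard way to cap a tertiary alcohol, and the primary iodide is inert to it.

Step 3
Reactants: 4 chloroacetaldehyde dimethyl acetal (2-chloro-1,1-dimethoxyethane); 3 triethyl[(4-iodo-2-methylbutan-2-yl)oxy]silane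
Product: 6 1-methoxy-5-methyl-5-(triethylsilyloxy)hex-1-yne, via sodium methoxyacetylide 5 (not isolated)
Conditions: NaNH2 (3 equiv), liq. NH3, −33 °C; then 3, THF, −33 °C to rt
Reagents that add atoms: sodium amide, [Na+].[NH2-] (its sodium stays only in intermediate 5)
Why: Classical alkoxyacetylide synthesis, in which NaNH2 effects the double elimination (loss of methanol and HCl) and metalation that turn the chloroacetal into acetylide 5, which is alkylated by SN2 at the unhindered primary iodide while the hindered tertiary silyl ether stays intact.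

Step 4
Reactants: 7 3-ethoxycyclobut-2-en-1-one; 8 benzyl alcohol
Product: 9 3-(benzyloxy)cyclobut-2-en-1-one
Conditions: BnOH (3 equiv), TsOH·H2O (cat.), toluene, 40 °C, reduced pressure (−EtOH)
Reagents that add atoms: none
Why: Acid-catalysed transetherification of a vinylogous ester by addition–elimination at C3 (the same pathway that hydrolyses this enol ether in aqueous acid), driven by removal of ethanol and run well below the temperature of electrocyclic ring opening.

Step 5
Reactants: 9 3-(benzyloxy)cyclobut-2-en-1-one; 6 1-methoxy-5-methyl-5-(triethylsilyloxy)hex-1-yne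
Product: 14 5-(benzyloxy)-3-methoxy-2-[3-methyl-3-(triethylsilyloxy)butyl]phenol, via vinylketene 10 (not isolated), via 4-vinylcyclobutenone 11 (not isolated), via dienylketene 12 (not isolated), via cyclohexadienone 13 (not isolated)
Conditions: toluene (0.5 M), sealed tube, 80 °C then 110 °C; then K2CO3, MeOH, rt
Reagents that add atoms: none
Why: Thermal conrotatory 4π opening of 9 gives vinylketene 10, whose ketene C=C adds ynol ether 6 in a regioselective [2+2] to give 4-vinylcyclobutenone 11; a second 4π opening gives dienylketene 12, which closes ring A by a disrotatory 6π-electrocyclisation (C4a–C8a) to cyclohexadienone 13 and tautomerises to phenol 14. The closest known reaction is the Danheiser benzannulation of cyclobutenones with alkoxyalkynes, applied here to a vinylogous-ester cyclobutenone. No stereocentre is formed. The selectivity needed is the orientation of the ketene–alkyne [2+2]: the nucleophilic, alkyl-bearing carbon of the ynol ether bonds to the electrophilic ketene carbonyl carbon, which puts the chain at C8 next to the new phenol (C8a) and the methoxy group at C7, while the benzyloxy group of 9 ends at C5 and C4a and C6 remain C–H. A methyl ynol ether is chosen because it cannot lose an alkene by retro-ene fragmentation on heating, and the carbonate methanolysis should return any product that was O-acylated by 10.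

Step 6
Reactants: 14 5-(benzyloxy)-3-methoxy-2-[3-methyl-3-(triethylsilyloxy)butyl]phenol; 15 (R)-1-phenylbut-3-en-1-ol
Product: 16 5-(benzyloxy)-1-methoxy-2-[3-methyl-3-(triethylsilyloxy)butyl]-3-{[(1S)-1-phenylbut-3-en-1-yl]oxy}benzene
Conditions: PPh3, DIAD, toluene, 0 °C to rt
Reagents that add atoms: none
Why: Mitsunobu etherification, in which the phenol oxygen displaces the activated benzylic hydroxyl by SN2 with inversion, so the purchased (R)-carbinol becomes the (S)-ether that is C2 of the target, the only free phenol (on C8a) being the only nucleophile.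

Step 7
Reactants: 16 5-(benzyloxy)-1-methoxy-2-[3-methyl-3-(triethylsilyloxy)butyl]-3-{[(1S)-1-phenylbut-3-en-1-yl]oxy}benzene
Product: 18 (3S)-3-{5-(benzyloxy)-3-methoxy-2-[3-methyl-3-(triethylsilyloxy)butyl]phenoxy}-3-phenylpropanal, via 1,2-diol 17 (not isolated)
Conditions: OsO4 (cat.), NaIO4, 2,6-lutidine, dioxane/H2O (3:1), rt
Reagents that add atoms: osmium tetroxide, O=[Os](=O)(=O)=O; sodium periodate, [Na+].[O-]I(=O)(=O)=O (reoxidant that replaces the oxygen delivered by osmium)
Why: Lemieux–Johnson oxidation, in which catalytic OsO4 dihydroxylates only the terminal alkene to diol 17 (the electron-rich arene, which ozone would attack, is left alone) and periodate cleaves it, while the lutidine-buffered medium avoids beta-elimination of the aryloxide and leaves the benzylic stereocentre untouched.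

Step 8
Reactants: 18 (3S)-3-{5-(benzyloxy)-3-methoxy-2-[3-methyl-3-(triethylsilyloxy)butyl]phenoxy}-3-phenylpropanal
Product: 19 (3S)-3-{5-(benzyloxy)-3-methoxy-2-[3-methyl-3-(triethylsilyloxy)butyl]phenoxy}-3-phenylpropanoic acid
Conditions: NaClO2, NaH2PO4, 2-methyl-2-butene (large excess), t-BuOH/H2O, 0 °C to rt
Reagents that add atoms: sodium chlorite, [Na+].[O-]Cl=O
Why: Pinnick oxidation at buffered pH, mild enough for the beta-aryloxy aldehyde and the silyl ether, with excess 2-methyl-2-butene scavenging hypochlorous acid so that the electron-rich ring is not chlorinated.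

Step 9
Reactants: 19 (3S)-3-{5-(benzyloxy)-3-methoxy-2-[3-methyl-3-(triethylsilyloxy)butyl]phenoxy}-3-phenylpropanoic acid
Product: 21 (2S)-5-(benzyloxy)-7-methoxy-8-[3-methyl-3-(triethylsilyloxy)butyl]-2-phenyl-2,3-dihydro-4H-chromen-4-one, via mixed anhydride 20 (not isolated)
Conditions: TFAA (1.5 equiv), CH2Cl2 (0.02 M), −20 to 0 °C; aq. NaHCO3
Reagents that add atoms: trifluoroacetic anhydride, O=C(OC(=O)C(F)(F)F)C(F)(F)F (its atoms stay only in intermediate 20)
Why: Intramolecular Friedel–Crafts acylation through mixed anhydride 20, in which C4a is the only free position ortho to the tethering oxygen and is activated by three oxygens (ortho to O1 and to the C5 benzyloxy group, para to the C7 methoxy group), so ring C should close as a six-membered ketone without a Lewis acid, and the stereocentre, beta to the new carbonyl, cannot enolise.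

Step 10
Reactants: 21 (2S)-5-(benzyloxy)-7-methoxy-8-[3-methyl-3-(triethylsilyloxy)butyl]-2-phenyl-2,3-dihydro-4H-chromen-4-one
Product: 22 (2S)-5-(benzyloxy)-8-(3-hydroxy-3-methylbutyl)-7-methoxy-2-phenyl-2,3-dihydro-4H-chromen-4-one
Conditions: HF·pyridine, pyridine, THF, 0 °C to rt
Reagents that add atoms: none
Why: Fluoride-driven Si–O cleavage frees the tertiary alcohol without passing through a tertiary cation, and the non-basic medium cannot open the flavanone by retro-oxa-Michael reaction, so C2 keeps its configuration.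

Step 11
Reactants: 22 (2S)-5-(benzyloxy)-8-(3-hydroxy-3-methylbutyl)-7-methoxy-2-phenyl-2,3-dihydro-4H-chromen-4-one
Product: 23 (2S)-5-hydroxy-8-(3-hydroxy-3-methylbutyl)-7-methoxy-2-phenyl-2,3-dihydro-4H-chromen-4-one
Conditions: H2 (1 atm), Pd/C (10%), EtOAc, rt, stopped at one equivalent of H2
Reagents that add atoms: none
Why: Hydrogenolysis of the aryl benzyl ether over Pd/C is much faster than cleavage of the benzylic C2–O1 bond or reduction of the aryl ketone, and the neutral conditions leave the stereocentre and the tertiary alcohol alone.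

Compound list
1 | 3-methylbutane-1,3-diol | CC(C)(O)CCO | starting material
2 | 4-iodo-2-methylbutan-2-ol | CC(C)(O)CCI | intermediate
3 | triethyl[(4-iodo-2-methylbutan-2-yl)oxy]silane | CC[Si](CC)(CC)OC(C)(C)CCI | intermediate
4 | chloroacetaldehyde dimethyl acetal (2-chloro-1,1-dimethoxyethane) | COC(CCl)OC | starting material
5 | sodium methoxyacetylide (not isolated) | COC#[C-].[Na+] | intermediate
6 | 1-methoxy-5-methyl-5-(triethylsilyloxy)hex-1-yne | COC#CCCC(C)(C)O[Si](CC)(CC)CC | intermediate
7 | 3-ethoxycyclobut-2-en-1-one | CCOC1=CC(=O)C1 | starting material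
8 | benzyl alcohol | OCc1ccccc1 | starting material
9 | 3-(benzyloxy)cyclobut-2-en-1-one | O=C1C=C(OCc2ccccc2)C1 | intermediate
10 | 3-(benzyloxy)buta-1,3-dien-1-one (vinylketene, not isolated) | O=C=CC(=C)OCc1ccccc1 | intermediate
11 | 4-[1-(benzyloxy)ethenyl]-3-methoxy-2-[3-methyl-3-(triethylsilyloxy)butyl]cyclobut-2-en-1-one (racemic, not isolated) | O=C1C(CCC(C)(C)O[Si](CC)(CC)CC)=C(OC)C1C(=C)OCc1ccccc1 | intermediate
12 | (3E)-5-(benzyloxy)-3-methoxy-2-[3-methyl-3-(triethylsilyloxy)butyl]hexa-1,3,5-trien-1-one (dienylketene, not isolated) | O=C=C(CCC(C)(C)O[Si](CC)(CC)CC)/C(OC)=C\C(=C)OCc1ccccc1 | intermediate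
13 | 5-(benzyloxy)-3-methoxy-2-[3-methyl-3-(triethylsilyloxy)butyl]cyclohexa-2,4-dien-1-one (not isolated) | O=C1CC(OCc2ccccc2)=CC(OC)=C1CCC(C)(C)O[Si](CC)(CC)CC | intermediate
14 | 5-(benzyloxy)-3-methoxy-2-[3-methyl-3-(triethylsilyloxy)butyl]phenol | COc1cc(OCc2ccccc2)cc(O)c1CCC(C)(C)O[Si](CC)(CC)CC | intermediate
15 | (R)-1-phenylbut-3-en-1-ol | O[C@H](CC=C)c1ccccc1 | starting material
16 | 5-(benzyloxy)-1-methoxy-2-[3-methyl-3-(triethylsilyloxy)butyl]-3-{[(1S)-1-phenylbut-3-en-1-yl]oxy}benzene | C=CC[C@H](Oc1cc(OCc2ccccc2)cc(OC)c1CCC(C)(C)O[Si](CC)(CC)CC)c1ccccc1 | intermediate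
17 | (4S)-4-{5-(benzyloxy)-3-methoxy-2-[3-methyl-3-(triethylsilyloxy)butyl]phenoxy}-4-phenylbutane-1,2-diol (both C2 epimers, not isolated) | OCC(O)C[C@H](Oc1cc(OCc2ccccc2)cc(OC)c1CCC(C)(C)O[Si](CC)(CC)CC)c1ccccc1 | intermediate
18 | (3S)-3-{5-(benzyloxy)-3-methoxy-2-[3-methyl-3-(triethylsilyloxy)butyl]phenoxy}-3-phenylpropanal | O=CC[C@H](Oc1cc(OCc2ccccc2)cc(OC)c1CCC(C)(C)O[Si](CC)(CC)CC)c1ccccc1 | intermediate
19 | (3S)-3-{5-(benzyloxy)-3-methoxy-2-[3-methyl-3-(triethylsilyloxy)butyl]phenoxy}-3-phenylpropanoic acid | OC(=O)C[C@H](Oc1cc(OCc2ccccc2)cc(OC)c1CCC(C)(C)O[Si](CC)(CC)CC)c1ccccc1 | intermediate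
20 | (3S)-3-{5-(benzyloxy)-3-methoxy-2-[3-methyl-3-(triethylsilyloxy)butyl]phenoxy}-3-phenylpropanoic trifluoroacetic anhydride (not isolated) | O=C(C[C@H](Oc1cc(OCc2ccccc2)cc(OC)c1CCC(C)(C)O[Si](CC)(CC)CC)c1ccccc1)OC(=O)C(F)(F)F | intermediate
21 | (2S)-5-(benzyloxy)-7-methoxy-8-[3-methyl-3-(triethylsilyloxy)butyl]-2-phenyl-2,3-dihydro-4H-chromen-4-one | COc1cc(OCc2ccccc2)c2c(c1CCC(C)(C)O[Si](CC)(CC)CC)O[C@H](c1ccccc1)CC2=O | intermediate
22 | (2S)-5-(benzyloxy)-8-(3-hydroxy-3-methylbutyl)-7-methoxy-2-phenyl-2,3-dihydro-4H-chromen-4-one | COc1cc(OCc2ccccc2)c2c(c1CCC(C)(C)O)O[C@H](c1ccccc1)CC2=O | intermediate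
23 | (2S)-5-hydroxy-8-(3-hydroxy-3-methylbutyl)-7-methoxy-2-phenyl-2,3-dihydro-4H-chromen-4-one (CNP0160063.1) | COc1cc(O)c2c(c1CCC(C)(C)O)O[C@H](c1ccccc1)CC2=O | target

Total step count: 11. Longest linear sequence: 10 steps (1 → 2 → 3 → 6 → 14 → 16 → 18 → 19 → 21 → 22 → 23; step 4 is the side branch).

Steps most likely to fail

Step 5 (benzannulation). The vinylogous-ester cyclobutenone may open too slowly, so that oligomerisation of the vinylketene or its capture by the product phenol outruns the [2+2]; the cycloaddition could also lose its orientation. The fallback sets out from iodide 3 and returns at phenol 14; it takes ring A from a purchased arene and substitutes it stepwise instead of building it. 2-Bromo-3-methoxyphenol is silylated (TIPSCl, imidazole, DMF) to (2-bromo-3-methoxyphenoxy)triisopropylsilane F1. Iodide 3 is converted with zinc dust and LiCl in THF into iodo[3-methyl-3-(triethylsilyloxy)butyl]zinc F2, and Negishi coupling with F1 (Pd(OAc)2, SPhos, THF, 50 °C) should give triethyl({4-[2-methoxy-6-(triisopropylsilyloxy)phenyl]-2-methylbutan-2-yl}oxy)silane F3, in which the chain already lies between the two differentiated oxygens. Iridium-catalysed C–H borylation ([Ir(cod)OMe]2, 4,4'-di-tert-butyl-2,2'-bipyridine, B2pin2, THF, 80 °C) should take the only ring C–H without an ortho neighbour and give the pinacol boronate F4, which is oxidised in the same flask (NaBO3·4H2O, THF/H2O) to 3-methoxy-4-[3-methyl-3-(triethylsilyloxy)butyl]-5-(triisopropylsilyloxy)phenol F5. Benzylation (BnBr, K2CO3, DMF) gives the benzyl ether F6, and TBAF (1 equiv, THF, 0 °C) should cleave the aryl silyl ether much faster than the hindered tertiary one, which gives 14.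

Step 9 (Friedel–Crafts closure). Acid set free during the acylation may strip or trifluoroacetylate the tertiary silyl ether and may ionise the benzylic aryl ether, which would erode the enantiomeric purity or lose the phenol by elimination; the anhydride may also trifluoroacetylate C6. The fallback sets out from phenol 14 and returns at flavanone 21; it makes the C4–C4a bond first and the C2–O1 bond last, with no acylium chemistry. Magnesium-mediated ortho-formylation of 14 (MgCl2, Et3N, paraformaldehyde, MeCN, reflux), which can reach only C4a, gives 6-(benzyloxy)-2-hydroxy-4-methoxy-3-[3-methyl-3-(triethylsilyloxy)butyl]benzaldehyde F7; propane-1,3-dithiol with catalytic I2 in CH2Cl2 gives the 1,3-dithiane F8. Double deprotonation (n-BuLi, 2.2 equiv, THF, −78 to −20 °C) and opening of (S)-styrene oxide at its CH2 terminus (Corey–Seebach alkylation) gives the (R)-carbinol F9. Intramolecular Mitsunobu etherification (PPh3, DIAD, THF) closes ring C with inversion to the (2S)-spiro-dithioketal F10, and MeI/CaCO3 in aqueous MeCN unmasks the C4 ketone to give 21.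

Step 6 (Mitsunobu etherification). The activated benzylic, homoallylic alcohol may eliminate to 1-phenylbuta-1,3-diene, partial ionisation may erode the inversion, and the ortho-substituted phenol may couple slowly. The fallback sets out from phenol 14 and returns at acid 19; it makes the C2–O bond by catalyst-controlled allylic substitution instead of stereospecific displacement. Methyl (E)-cinnamyl carbonate F11 (from cinnamyl alcohol, ClCO2Me, pyridine) reacts with 14 and a stoichiometric base under [Ir(cod)Cl]2 and a chiral phosphoramidite ligand (the enantiomer that gives the (S)-ether) in an iridium-catalysed asymmetric allylic etherification, which should give the branched (S)-1-phenylallyl aryl ether F12. Hydroboration–oxidation (9-BBN, THF; NaBO3·4H2O) gives the (3S)-3-aryloxy-3-phenylpropan-1-ol F13, and TEMPO/PhI(OAc)2 in aqueous MeCN oxidises it to 19.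

Further compounds
F1 | step 5 | (2-bromo-3-methoxyphenoxy)triisopropylsilane | COc1cccc(O[Si](C(C)C)(C(C)C)C(C)C)c1Br
F2 | step 5 | iodo[3-methyl-3-(triethylsilyloxy)butyl]zinc | CC[Si](CC)(CC)OC(C)(C)CC[Zn]I
F3 | step 5 | triethyl({4-[2-methoxy-6-(triisopropylsilyloxy)phenyl]-2-methylbutan-2-yl}oxy)silane | COc1cccc(O[Si](C(C)C)(C(C)C)C(C)C)c1CCC(C)(C)O[Si](CC)(CC)CC
F4 | step 5 | 2-{3-methoxy-4-[3-methyl-3-(triethylsilyloxy)butyl]-5-(triisopropylsilyloxy)phenyl}-4,4,5,5-tetramethyl-1,3,2-dioxaborolane | COc1cc(B2OC(C)(C)C(C)(C)O2)cc(O[Si](C(C)C)(C(C)C)C(C)C)c1CCC(C)(C)O[Si](CC)(CC)CC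
F5 | step 5 | 3-methoxy-4-[3-methyl-3-(triethylsilyloxy)butyl]-5-(triisopropylsilyloxy)phenol | COc1cc(O)cc(O[Si](C(C)C)(C(C)C)C(C)C)c1CCC(C)(C)O[Si](CC)(CC)CC
F6 | step 5 | {5-(benzyloxy)-3-methoxy-2-[3-methyl-3-(triethylsilyloxy)butyl]phenoxy}triisopropylsilane | COc1cc(OCc2ccccc2)cc(O[Si](C(C)C)(C(C)C)C(C)C)c1CCC(C)(C)O[Si](CC)(CC)CC
F7 | step 9 | 6-(benzyloxy)-2-hydroxy-4-methoxy-3-[3-methyl-3-(triethylsilyloxy)butyl]benzaldehyde | COc1cc(OCc2ccccc2)c(C=O)c(O)c1CCC(C)(C)O[Si](CC)(CC)CC
F8 | step 9 | 3-(benzyloxy)-2-(1,3-dithian-2-yl)-5-methoxy-6-[3-methyl-3-(triethylsilyloxy)butyl]phenol | COc1cc(OCc2ccccc2)c(C2SCCCS2)c(O)c1CCC(C)(C)O[Si](CC)(CC)CC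
F9 | step 9 | 3-(benzyloxy)-2-{2-[(2R)-2-hydroxy-2-phenylethyl]-1,3-dithian-2-yl}-5-methoxy-6-[3-methyl-3-(triethylsilyloxy)butyl]phenol | COc1cc(OCc2ccccc2)c(C2(C[C@@H](O)c3ccccc3)SCCCS2)c(O)c1CCC(C)(C)O[Si](CC)(CC)CC
F10 | step 9 | (2S)-5-(benzyloxy)-7-methoxy-8-[3-methyl-3-(triethylsilyloxy)butyl]-2-phenylspiro[chromane-4,2'-[1,3]dithiane] | COc1cc(OCc2ccccc2)c2c(c1CCC(C)(C)O[Si](CC)(CC)CC)O[C@H](c1ccccc1)CC21SCCCS1
F11 | step 6 | methyl (2E)-3-phenylprop-2-en-1-yl carbonate | COC(=O)OC/C=C/c1ccccc1
F12 | step 6 | 5-(benzyloxy)-1-methoxy-2-[3-methyl-3-(triethylsilyloxy)butyl]-3-{[(1S)-1-phenylprop-2-en-1-yl]oxy}benzene | C=C[C@H](Oc1cc(OCc2ccccc2)cc(OC)c1CCC(C)(C)O[Si](CC)(CC)CC)c1ccccc1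
F13 | step 6 | (3S)-3-{5-(benzyloxy)-3-methoxy-2-[3-methyl-3-(triethylsilyloxy)butyl]phenoxy}-3-phenylpropan-1-ol | OCC[C@H](Oc1cc(OCc2ccccc2)cc(OC)c1CCC(C)(C)O[Si](CC)(CC)CC)c1ccccc1
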